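The constants used here are made up; no experiment stands behind them.

I keep a ledger of the charge of starting material, the limiting reagent, to see which temperature leaves what in the flask at the end, and I open it on gamma.

the same everywhere: starting material 1.0 mM; time 8.0 s

|  | temperature |
|---|---|
| eta | 78 °C |
| gamma | 86 °C |
| theta | 70 °C |

    starting material → ring (k1 = 0.065 s⁻¹, Ea1 = 86.0 kJ mol⁻¹)
    ring → over-reaction product (k2 = 0.024 s⁻¹, Ea2 = 87.0 kJ mol⁻¹)
    2 starting material → open dimer (k3 = 27 M⁻¹ s⁻¹, Ea3 = 46.0 kJ mol⁻¹)
    ring ⇌ isomer of the product (K4 = 1.1, k4 = 0.0044 s⁻¹, Ea4 = 108 kJ mol⁻¹, ΔH4 = 36.0 kJ mol⁻¹)
    (constants at 70 °C)

- percent here means starting material units held: one open dimer counts as two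
- two of one species on the left: rate k times its square, two consumed each time
- constants are those at 70 °C; use the activation energies and enthalpies for any other temperature

1. which of these there is most of at the end, counted by the starting material in it, eta (open dimer / over-reaction product / ring / starting material)
2. which of these there is most of at the end, counted by the starting material in it, gamma (open dimer / over-reaction product / ring / starting material)
3. which of these there is most of at the end, counted by the starting material in it, theta (open dimer / over-reaction product / ring / starting material)
4. the largest of these amounts at the end, in percent of the starting material charged, eta
5. the largest of these amounts at the end, in percent of the starting material charged, gamma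
6. the largest of these amounts at the end, in percent of the starting material charged, theta

At 86 °C the Arrhenius law gives ring closure the constant k_r = 0.249 s⁻¹. The open dimer takes starting material at full charge with k_d = 0.111 s⁻¹, which is 2 times its constant times the charge. Their quotient S = k_r/k_d, here 2.25, is the split number: how many times faster starting material leaves toward ring than toward open dimer at the start.

I solve the two ends first. With k_d struck from the rate law, starting material decays as exp(−k_r t) and what leaves it is booked to ring; with k_r struck, what leaves it is booked to open dimer. The rate law joins these ends exactly: with u = 1 − exp(−k_r t), the fraction left is (1 − u)/(1 + u/S), and the fraction booked through ring is S·ln(1 + u/S).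

For gamma at 8.0 s, u is 0.864, so 9.86% stays as starting material, 73.1% has passed through ring, and the remaining 17.1% closes the books as open dimer. The ring entry divides further: steps 2 and 4 together take ring forward with a constant of 0.117 s⁻¹, a half-life of 5.92 s with the way back from the isomer of the product not counted, and my hand reckoning stops there.

For theta, S is 1.20 and u is 0.405, so 44.5% stays, 34.9% passes through ring and 20.6% is open dimer. I therefore commit to starting material as the largest entry in theta.

The forecast names ring at 41.3% for eta, ring at 40% for gamma and starting material at 44.5% for theta, and its stated method is: “Treat the starting material (SM) exactly”.

The flasks end with ring at 41.3% in eta, ring at 40.1% in gamma and starting material at 44.5% in theta. In gamma at 8.00 s, ring is made at 0.533 of the rate at which it is used up, each step taken net. Charging 4.0 mM in place of 1.0 mM in the gamma flask, with the time held, leaves u alone and brings S down to 0.562, so the ledger books 42.3% as open dimer. That neighbour flask ends with 42.3% of open dimer and 27.6% of ring.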